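**Retrosynthetic overview**
1. The target is a (2R,3R)-trans-2-aryl-3-methyl-2,3-dihydrobenzofuran. Both benzene rings are bought, the dihydrofuran ring is the only ring made and is closed last, and the (E)-propenyl group is added afterwards by Suzuki coupling of a C5 bromide.
2. Key disconnection, C2–C3 and O1–C2 in one operation: a formal [4+1] annulation of an ortho-quinone methide (C3–C3a–C7a–O1) with a chiral 3,4,5-trimethoxybenzyl sulfonium ylide (C2 with its aryl group).
3. Enabling feature: C3 is a benzylic CH(CH3) ortho to the phenolic oxygen O1 of the guaiacol ring, so C3=C3a–C7a=O1 can be unveiled as a 1-oxadiene. C2 is a benzylic carbon bound to both C3 and O1, so it can act first as a nucleophile and then as an electrophile.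
4. Stereoconvergence: the quinone methide comes from a racemic 2-(1-sulfonylethyl)phenol whose stereocentre is erased. The sulfide sets C2, and trans-selective addition relays this to C3.
5. Precursors: the sulfone from 5-bromo-ortho-vanillin (Grignard addition, sulfinate substitution), and the sulfonium salt from 3,4,5-trimethoxybenzyl bromide and isothiocineole.

Key step: step 4

Remark: p-toluenesulfinic acid is liberated from its sodium salt just before use, and the (1S,4S,5S) antipode of isothiocineole is taken as purchasable (it is also one step from (S)-limonene, sulfur and γ-terpinene).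

**Step 1**
Reactants: 1 5-bromo-2-hydroxy-3-methoxybenzaldehyde
Product: 2 rac-4-bromo-2-(1-hydroxyethyl)-6-methoxyphenol
Conditions: MeMgBr (2.5 equiv), THF, 0 °C to rt; then sat. aq. NH4Cl
Reagents that add atoms: methylmagnesium bromide, C[Mg]Br
Why: Grignard 1,2-addition to the aldehyde after the first equivalent has deprotonated the phenol; the aryl bromide is inert to MeMgBr at this temperature, and the new carbinol centre is left racemic on purpose because step 4 erases it.

**Step 2**
Reactants: 2 rac-4-bromo-2-(1-hydroxyethyl)-6-methoxyphenol
Product: 3 rac-4-bromo-2-methoxy-6-[1-(4-methylbenzenesulfonyl)ethyl]phenol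
Conditions: p-TolSO2H (1.5 equiv), MgSO4, CH2Cl2, rt
Reagents that add atoms: 4-methylbenzenesulfinic acid, Cc1ccc(cc1)S(=O)O
Why: Acid-promoted SN1-type substitution of the ortho-hydroxybenzylic alcohol by the soft sulfur nucleophile (S-alkylation of a sulfinate to a sulfone), the usual entry to 2-(1-sulfonylalkyl)phenols; the centre stays racemic and is destroyed later.

**Step 3**
Reactants: 4 5-(bromomethyl)-1,2,3-trimethoxybenzene; 5 (1S,4S,5S)-4,7,7-trimethyl-6-thiabicyclo[3.2.1]octane (isothiocineole)
Product: 6 (3,4,5-trimethoxybenzyl)sulfonium triflate of 5, with the benzyl group on the sulfur lone pair remote from the trimethylene bridge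
Conditions: LiOTf (5 equiv), CH2Cl2/H2O (1:1), rt
Reagents that add atoms: lithium trifluoromethanesulfonate, [Li+].[O-]S(=O)(=O)C(F)(F)F
Why: SN2 S-alkylation of the thioether by the benzylic bromide with in-situ anion metathesis to the non-nucleophilic triflate, which suppresses dealkylation by bromide; alkylation on the exposed lone pair should give one diastereomer at sulfur.

**Step 4**
Reactants: 3 rac-4-bromo-2-methoxy-6-[1-(4-methylbenzenesulfonyl)ethyl]phenol; 6 sulfonium triflate
Product: 10 (2R,3R)-5-bromo-7-methoxy-3-methyl-2-(3,4,5-trimethoxyphenyl)-2,3-dihydro-1-benzofuran, via ortho-quinone methide 7 (not isolated), via sulfonium benzylide 8 (not isolated), via anti-betaine 9 (not isolated)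
Conditions: Cs2CO3 (3 equiv), MeCN, −20 °C to rt (6 in slight excess)
Reagents that add atoms: none
Why: Proposed new method: Cs2CO3 turns racemic 3 by E1cB loss of sulfinate into the planar, achiral ortho-quinone methide 7, so that both enantiomers of 3 are funnelled into one intermediate, and deprotonates 6 to the semistabilised benzylide 8; the ylide carbon adds to the exocyclic methide carbon of 7 (C2–C3 bond, driven by rearomatisation) to give betaine 9, whose phenoxide displaces the sulfide at the same carbon (O1–C2 bond), a formal [4+1] annulation in which the future C2 is first donor and then acceptor. The closest known reactions are the base-mediated [4+1] annulation of ortho-quinone methides, released from 2-(1-sulfonylalkyl)phenols, with carbonyl-stabilised sulfonium ylides to trans-2,3-dihydrobenzofurans, and asymmetric benzylidene transfer from isothiocineole-derived benzylsulfonium salts to aldehydes, imines and enones; what is new is their union, a chiral semistabilised ylide on an ortho-quinone methide. The dihydrofuran ring closes in a 5-exo-tet SN2 displacement with inversion at C2. C2 is controlled by the sulfide: 6 is a single diastereomer at sulfur, the aryl group of 8 turns away from the gem-dimethyl carbon and the methide approaches the ylide face remote from it, which by this model makes the sulfonium-bearing carbon of 9 (S) and, after inversion, C2 (R). C3 is set in the same addition by its relative topicity: as in ylide epoxidation and cyclopropanation, the betaine diastereomer 9 that keeps the ylide aryl and the methide methyl apart should be favoured, and it closes to the 2,3-trans ring with 3R. The step needs conjugate addition to outrun tautomerisation of 7 to the 2-vinylphenol and its [4+2] self-dimerisation, which the reversible storage of 7 as its sulfinate adduct 3, the excess of 8 and the electron-poor brominated methide should secure, and the bromine stands in for the propenyl group because an electron-rich styrene would trap 7 in a hetero-Diels–Alder reaction.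

**Step 5**
Reactants: 10 (2R,3R)-5-bromo-7-methoxy-3-methyl-2-(3,4,5-trimethoxyphenyl)-2,3-dihydro-1-benzofuran; 11 (E)-4,4,5,5-tetramethyl-2-(prop-1-en-1-yl)-1,3,2-dioxaborolane
Product: 12 (2R,3R)-7-methoxy-3-methyl-5-[(1E)-prop-1-en-1-yl]-2-(3,4,5-trimethoxyphenyl)-2,3-dihydro-1-benzofuran
Conditions: Pd(dppf)Cl2·CH2Cl2 (5 mol %), K2CO3 (3 equiv), 1,4-dioxane/H2O (4:1), 80 °C
Reagents that add atoms: none
Why: Suzuki–Miyaura cross-coupling at the C5–Br bond with retention of the (E)-alkenyl geometry of the boronate; the two sp3 stereocentres carry no hydrogen acidic towards carbonate and are not touched.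

**Compound list**
1 | 5-bromo-2-hydroxy-3-methoxybenzaldehyde | O=Cc1cc(Br)cc(OC)c1O | starting material
2 | rac-4-bromo-2-(1-hydroxyethyl)-6-methoxyphenol | CC(O)c1cc(Br)cc(OC)c1O | intermediate
3 | rac-4-bromo-2-methoxy-6-[1-(4-methylbenzenesulfonyl)ethyl]phenol | Cc1ccc(cc1)S(=O)(=O)C(C)c1cc(Br)cc(OC)c1O | intermediate
4 | 5-(bromomethyl)-1,2,3-trimethoxybenzene | COc1cc(CBr)cc(OC)c1OC | starting material
5 | (1S,4S,5S)-4,7,7-trimethyl-6-thiabicyclo[3.2.1]octane (isothiocineole) | C[C@H]1CC[C@H]2C[C@@H]1SC2(C)C | starting material
6 | S-(3,4,5-trimethoxybenzyl)sulfonium triflate of 5, benzyl on the sulfur face remote from the trimethylene bridge | C[C@H]1CC[C@H]2C[C@@H]1[S@+](Cc1cc(OC)c(OC)c(OC)c1)C2(C)C.[O-]S(=O)(=O)C(F)(F)F | intermediate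
7 | (6E)-4-bromo-6-ethylidene-2-methoxycyclohexa-2,4-dien-1-one (ortho-quinone methide) | C/C=C1\C=C(Br)C=C(OC)C1=O | intermediate
8 | sulfonium benzylide of 6 (carbanion on the benzylic carbon, sulfur as in 6) | C[C@H]1CC[C@H]2C[C@@H]1[S@+]([CH-]c1cc(OC)c(OC)c(OC)c1)C2(C)C | intermediate
9 | anti-betaine: 4-bromo-2-methoxyphenolate carrying at C6 the CH(CH3)–CH(aryl)(sulfonium) chain, ArCH(CH3) carbon (R), sulfonium-bearing carbon (S) | C[C@H]1CC[C@H]2C[C@@H]1[S@+]([C@H](c1cc(OC)c(OC)c(OC)c1)[C@H](C)c1cc(Br)cc(OC)c1[O-])C2(C)C | intermediate
10 | (2R,3R)-5-bromo-7-methoxy-3-methyl-2-(3,4,5-trimethoxyphenyl)-2,3-dihydro-1-benzofuran (trans) | Brc1cc(OC)c2c(c1)[C@@H](C)[C@H](c1cc(OC)c(OC)c(OC)c1)O2 | intermediate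
11 | (E)-4,4,5,5-tetramethyl-2-(prop-1-en-1-yl)-1,3,2-dioxaborolane | C/C=C/B1OC(C)(C)C(C)(C)O1 | starting material
12 | (2R,3R)-7-methoxy-3-methyl-5-[(1E)-prop-1-en-1-yl]-2-(3,4,5-trimethoxyphenyl)-2,3-dihydro-1-benzofuran | C/C=C/c1cc(OC)c2c(c1)[C@@H](C)[C@H](c1cc(OC)c(OC)c(OC)c1)O2 | target

**Step count and risks**
Total step count: 5. Longest linear sequence: 4 steps (steps 1, 2, 4 and 5; step 3 is the side branch).

Steps most likely to fail:

Step 4 (Proposed new method). Three things may go wrong:
- The quinone methide may be lost to base-induced tautomerisation to the 2-vinylphenol, or to self-dimerisation, before the ylide captures it.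
- Facial selection at the ylide carbon may be low or opposite to the model; the sense of induction is a prediction that has to be checked on the first run.
- The relative topicity of the addition may deliver cis material. The cis isomer has to be removed by chromatography and must not be equilibrated with acid: it carries the wrong C3, and acid epimerisation at C2 would turn it into the enantiomer of 10.

The fallback uses known chemistry, sets out from diol 2 and returns to the route at 10. Oxidation of the benzylic alcohol of 2 with activated MnO2 (CH2Cl2) should give 1-(5-bromo-2-hydroxy-3-methoxyphenyl)ethan-1-one F1. Williamson etherification with bromide 4 (K2CO3, DMF) gives 1-{5-bromo-3-methoxy-2-[(3,4,5-trimethoxyphenyl)methoxy]phenyl}ethan-1-one F2. Condensation with hydrazine hydrate (EtOH, cat. AcOH, reflux) gives the hydrazone (1-{5-bromo-3-methoxy-2-[(3,4,5-trimethoxyphenyl)methoxy]phenyl}ethylidene)hydrazine F3. Oxidation with MnO2 gives 5-bromo-1-(1-diazoethyl)-3-methoxy-2-[(3,4,5-trimethoxyphenyl)methoxy]benzene F4, which is not isolated. It is treated with a chiral dirhodium tetracarboxylate of the phthalimido-adamantylacetate type, in the antipode that delivers 3R, so that the donor/donor carbene inserts into the benzylic O–CH2 bond. This should give the cis isomer (2S,3R)-5-bromo-7-methoxy-3-methyl-2-(3,4,5-trimethoxyphenyl)-2,3-dihydro-1-benzofuran F5. A short treatment with CF3CO2H in CH2Cl2 then epimerises C2 through the ring-opened benzylic cation to the more stable trans isomer, which is 10.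

Step 2. Ionisation of the secondary ortho-hydroxybenzylic alcohol may lead to self-condensation (ether formation, dimerisation of the transient quinone methide) faster than capture by sulfinate, and the substitution is reversible. The fallback sets out from aldehyde 1 and returns at 10, by-passing 2 and 3. O-acylation of 1 with Boc2O (cat. DMAP, CH2Cl2) gives tert-butyl (4-bromo-2-formyl-6-methoxyphenyl) carbonate F6. Addition of MeMgBr at −78 °C in THF triggers the known alkoxide-to-carbonate transfer and β-elimination that releases the same quinone methide 7 on warming. The cold solution is transferred to ylide 8, pre-formed from 6 with LiHMDS at −78 °C, and warmed, which should give 10.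

Step 5. Protodeboronation of the alkenyl boronate, partial loss of alkene geometry through palladium hydride species, or slow oxidative addition into the electron-rich aryl bromide may erode the coupling. The fallback sets out from bromide 10 and returns at 12. Suzuki–Miyaura coupling with allylboronic acid pinacol ester (Pd(PPh3)4, CsF, THF, reflux) gives (2R,3R)-7-methoxy-3-methyl-5-(prop-2-en-1-yl)-2-(3,4,5-trimethoxyphenyl)-2,3-dihydro-1-benzofuran F7, a partner with no alkene geometry to lose. Isomerisation with a catalytic amount of PdCl2(MeCN)2 in toluene at 60 °C then moves the double bond into conjugation under thermodynamic control and should give the (E)-propenyl compound 12.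

**Further compounds**
F1 | step 4 | 1-(5-bromo-2-hydroxy-3-methoxyphenyl)ethan-1-one | CC(=O)c1cc(Br)cc(OC)c1O
F2 | step 4 | 1-{5-bromo-3-methoxy-2-[(3,4,5-trimethoxyphenyl)methoxy]phenyl}ethan-1-one | CC(=O)c1cc(Br)cc(OC)c1OCc1cc(OC)c(OC)c(OC)c1
F3 | step 4 | (1-{5-bromo-3-methoxy-2-[(3,4,5-trimethoxyphenyl)methoxy]phenyl}ethylidene)hydrazine | CC(=NN)c1cc(Br)cc(OC)c1OCc1cc(OC)c(OC)c(OC)c1
F4 | step 4 | 5-bromo-1-(1-diazoethyl)-3-methoxy-2-[(3,4,5-trimethoxyphenyl)methoxy]benzene | CC(=[N+]=[N-])c1cc(Br)cc(OC)c1OCc1cc(OC)c(OC)c(OC)c1
F5 | step 4 | (2S,3R)-5-bromo-7-methoxy-3-methyl-2-(3,4,5-trimethoxyphenyl)-2,3-dihydro-1-benzofuran (cis) | Brc1cc(OC)c2c(c1)[C@@H](C)[C@@H](c1cc(OC)c(OC)c(OC)c1)O2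
F6 | step 2 | tert-butyl (4-bromo-2-formyl-6-methoxyphenyl) carbonate | O=Cc1cc(Br)cc(OC)c1OC(=O)OC(C)(C)C
F7 | step 5 | (2R,3R)-7-methoxy-3-methyl-5-(prop-2-en-1-yl)-2-(3,4,5-trimethoxyphenyl)-2,3-dihydro-1-benzofuran | C=CCc1cc(OC)c2c(c1)[C@@H](C)[C@H](c1cc(OC)c(OC)c(OC)c1)O2
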